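Ring C (the pyranone) is formed last: O1–C2 by cyclodehydration and C3–C(O)Ph by Claisen/Baker–Venkataraman benzoylation of an ortho-hydroxyacetophenone, whose acetyl group comes from Friedel–Crafts acetylation of a symmetrical 2-aryl-resorcinol.
In ring D (the piperidine), the CH2 at C5' is traced back to a geminal diester (Krapcho, then Barton), the handle left by the key step.
Key disconnection: N1'–C2' and C5'–C6' of ring D, a formal (4+2) annulation of a racemic 2-aryl cyclobutane-1,1-diester with N-methylmethanimine (from the triazinane) under a chiral Lewis acid, which sets C2'.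
The strategy rests on C2' being benzylic to C8 of ring A, which carries oxygen on both ortho carbons (C7, C8a) and on the para carbon (C5); this 2,4,6-trioxygenated ring stabilises a cation at C2', so the cyclobutane C–C bond heterolyses readily.
The cyclobutane comes from 2,6-bis(benzyloxy)-4-methoxystyrene and dimethyl methylidenemalonate by (2+2); ring order: cyclobutane, then ring D, then ring C (rings A and B are bought).

Key step: step 6

Assumption: the sense of induction of the chiral copper catalyst in step 6 cannot be predicted with confidence; the ligand enantiomer that gives (R) at C2' is to be identified in a first experiment, and its mirror image would give the (S) series.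
Numbering: flavone locants for rings A and C; primed locants for ring D (N1', C2' bonded to C8, C6' = NCH2).

Step 1
Reactants: 1 2,4,6-trihydroxybenzaldehyde
Product: 2 2,6-dihydroxy-4-methoxybenzaldehyde
Conditions: Me2SO4 (1.0 equiv), K2CO3 (1.0 equiv), acetone, 0 °C to rt
Reagents that add atoms: dimethyl sulfate, COS(=O)(=O)OC
Why: Williamson O-methylation in which one equivalent of weak base ionises mainly the para hydroxyl, the most acidic one and the only one not hydrogen-bonded to the formyl group, so that methylation should fall chiefly at O4 and over-methylated material is removed by chromatography.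

Step 2
Reactants: 2 2,6-dihydroxy-4-methoxybenzaldehyde; 3 benzyl bromide
Product: 4 2,6-bis(benzyloxy)-4-methoxybenzaldehyde
Conditions: BnBr (2.5 equiv), K2CO3 (3 equiv), Bu4NI (cat.), DMF, 60 °C
Reagents that add atoms: benzyl bromide (second equivalent), BrCc1ccccc1
Why: Twofold Williamson benzylation, one molecule of benzyl bromide per phenol, in warm DMF overcomes the hydrogen bonds of the two ortho phenols to the aldehyde and installs ethers that tolerate the Lewis acids of steps 5 and 6 and are removable by hydrogenolysis without touching the C5 methyl ether.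

Step 3
Reactants: 4 2,6-bis(benzyloxy)-4-methoxybenzaldehyde
Product: 5 1,3-bis(benzyloxy)-2-ethenyl-5-methoxybenzene
Conditions: Ph3PCH3Br, KOtBu, THF, 0 °C to rt
Reagents that add atoms: methyltriphenylphosphonium bromide, C[P+](c1ccccc1)(c1ccccc1)c1ccccc1.[Br-]
Why: Wittig methylenation with the non-stabilised ylide converts the hindered, non-enolisable aldehyde into the styrene under basic conditions that the acid-sensitive electron-rich alkene tolerates.

Step 4
Reactants: 6 dimethyl malonate
Product: 7 dimethyl 2-methylidenepropanedioate
Conditions: (CH2O)n, iPr2NH2+ CF3CO2− (1 equiv), CF3CO2H (cat.), THF, reflux; used at once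
Reagents that add atoms: paraformaldehyde (as formaldehyde), C=O
Why: Mannich-type condensation of the malonate with the diisopropyliminium ion of formaldehyde and loss of the amine (a Knoevenagel-type methylenation) gives the methylidenemalonate, which is used immediately because it polymerises.

Step 5
Reactants: 5 1,3-bis(benzyloxy)-2-ethenyl-5-methoxybenzene; 7 dimethyl 2-methylidenepropanedioate
Product: 8 rac-dimethyl 2-[2,6-bis(benzyloxy)-4-methoxyphenyl]cyclobutane-1,1-dicarboxylate
Conditions: Yb(OTf)3 (5 mol %), 4 Å MS, CH2Cl2, −78 °C; Et3N quench at −78 °C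
Reagents that add atoms: none
Why: Lewis-acid-catalysed stepwise (2+2) cycloaddition in which the terminal carbon of the strongly nucleophilic styrene adds to the Yb(OTf)3-bound methylidenemalonate and the benzylic cation–malonate zwitterion collapses at low temperature to the cyclobutane with the aryl group next to the diester carbon, as a racemate, which is what the enantioconvergent step 6 requires.

Step 6
Reactants: 8 rac-dimethyl 2-[2,6-bis(benzyloxy)-4-methoxyphenyl]cyclobutane-1,1-dicarboxylate; 9 1,3,5-trimethyl-1,3,5-triazinane
Product: 11 dimethyl (R)-6-[2,6-bis(benzyloxy)-4-methoxyphenyl]-1-methylpiperidine-3,3-dicarboxylate, via N-methylmethanimine 10 (not isolated)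
Conditions: Cu(OTf)2 (10 mol %), chiral isopropyl-trisoxazoline ligand (12 mol %, one enantiomer), 4 Å MS, CH2Cl2, −20 °C; 9 (0.40 equiv, three imine units per molecule) added over 6 h
Reagents that add atoms: none
Why: Proposed new method: the Cu(OTf)2–trisoxazoline complex chelates the geminal diester of 8 and heterolyses the bond between the malonate carbon and the aryl-bearing carbon, giving a benzylic cation at the future C2' (an oxocarbenium-like quinoid ion stabilised by the three ring oxygens) paired with the copper-bound malonate; N-methylmethanimine 10, released from 9 by the same Lewis acid, captures the cation through nitrogen and the malonate then adds to the resulting N-methyliminium carbon C6'. The closest known reactions are the racemic Lewis-acid (4+2) annulations of 2-aryl cyclobutane-1,1-diesters with imines and with triazinanes as formaldimine sources, and the enantioconvergent annulations of donor–acceptor cyclopropanes with imines under chiral Lewis acids; an enantioselective version on a cyclobutane with a formaldimine has not been shown. Ring D closes by intramolecular Mannich attack of C5' on C6', a 6-endo-trig closure. C2' is the only new stereocentre and is set in the N–C2' bond formation: because ionisation is fast and reversible with this donor, both enantiomers of 8 should funnel into one ion pair, in which the ligand side arms around copper, held three atoms away through C3' and C4', shield one face of the planar cation, so that the ligand enantiomer decides (R). The step needs capture at nitrogen to outrun proton loss from the zwitterion and self-alkylation of the electron-rich ring, and a free Lewis acid despite the amines; the localisation of charge at C2', the benzyloxy groups that block both ortho positions, and the slow dosing of 9 are meant to secure this.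

Step 7
Reactants: 11 dimethyl (R)-6-[2,6-bis(benzyloxy)-4-methoxyphenyl]-1-methylpiperidine-3,3-dicarboxylate
Product: 12 methyl (6R)-6-[2,6-bis(benzyloxy)-4-methoxyphenyl]-1-methylpiperidine-3-carboxylate (mixture of C3 epimers)
Conditions: LiCl (3 equiv), H2O (2 equiv), DMSO, 150 °C
Reagents that add atoms: none
Why: Krapcho dealkoxycarbonylation, in which chloride demethylates one ester and the carboxylate loses CO2 under neutral conditions that leave the benzyl ethers and C2' untouched; the new centre at C5' forms as an epimer mixture, which does not matter because the centre is removed in step 9.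

Step 8
Reactants: 12 methyl (6R)-6-[2,6-bis(benzyloxy)-4-methoxyphenyl]-1-methylpiperidine-3-carboxylate
Product: 13 (6R)-6-[2,6-bis(benzyloxy)-4-methoxyphenyl]-1-methylpiperidine-3-carboxylic acid (mixture of C3 epimers)
Conditions: LiOH·H2O, THF/MeOH/H2O, rt; aq. HCl to pH 6–7
Reagents that add atoms: lithium hydroxide, [Li+].[OH-]
Why: Saponification of the remaining methyl ester at room temperature gives the amino acid, isolated at its isoelectric point, and the base cannot epimerise C2', which carries no acidifying group.

Step 9
Reactants: 13 (6R)-6-[2,6-bis(benzyloxy)-4-methoxyphenyl]-1-methylpiperidine-3-carboxylic acid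
Product: 15 (R)-2-[2,6-bis(benzyloxy)-4-methoxyphenyl]-1-methylpiperidine, via Barton ester 14 (not isolated)
Conditions: N-hydroxypyridine-2(1H)-thione, DCC, DMAP (cat.), CH2Cl2, rt, dark; then t-BuSH, visible light, 0 °C to rt
Reagents that add atoms: none
Why: Barton reductive decarboxylation, in which the O-acyl thiohydroxamate fragments under visible light to CO2 and the secondary C5' radical, which the thiol reduces in a chain process run at or below room temperature so that the C2'–H bond is left alone.

Step 10
Reactants: 15 (R)-2-[2,6-bis(benzyloxy)-4-methoxyphenyl]-1-methylpiperidine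
Product: 16 5-methoxy-2-[(2R)-1-methylpiperidin-2-yl]benzene-1,3-diol
Conditions: H2 (1 atm), 10% Pd/C, EtOAc/MeOH, rt; used directly
Reagents that add atoms: none
Why: Hydrogenolysis of the two aryl benzyl ethers over Pd/C should be much faster than cleavage of the ring C2'–N bond of a free tertiary amine whose aryl group is shielded by two ortho substituents, so the symmetrical resorcinol should form with the stereocentre intact.

Step 11
Reactants: 16 5-methoxy-2-[(2R)-1-methylpiperidin-2-yl]benzene-1,3-diol
Product: 17 1-[2,4-dihydroxy-6-methoxy-3-[(2R)-1-methylpiperidin-2-yl]phenyl]ethan-1-one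
Conditions: BF3·OEt2 (4 equiv), then Ac2O (1.5 equiv), CH2Cl2, 0 °C to rt; K2CO3, MeOH/H2O work-up
Reagents that add atoms: acetic anhydride, CC(=O)OC(C)=O
Why: Friedel–Crafts C-acetylation in which nitrogen is tied up as its BF3 adduct, the two free ring positions are equivalent by symmetry and activated by three oxygens, the first acetyl group deactivates the ring against a second, and the basic methanolysis returns any phenolic acetate.

Step 12
Reactants: 17 1-[2,4-dihydroxy-6-methoxy-3-[(2R)-1-methylpiperidin-2-yl]phenyl]ethan-1-one; 18 benzoyl chloride
Product: 19 1-[2,4-dihydroxy-6-methoxy-3-[(2R)-1-methylpiperidin-2-yl]phenyl]-3-phenylpropane-1,3-dione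
Conditions: LiN(SiMe3)2 (4.5 equiv), THF, −78 to −10 °C; PhCOCl (1.05 equiv), −78 °C to rt; aq. HCl to pH 7
Reagents that add atoms: none
Why: Claisen-type C-benzoylation of the lithium enolate within the trilithiated dihydroxyacetophenone gives the 1,3-diketone directly, and any ortho O-benzoate converges on the same product by Baker–Venkataraman O-to-C acyl shift under the excess base.

Step 13
Reactants: 19 1-[2,4-dihydroxy-6-methoxy-3-[(2R)-1-methylpiperidin-2-yl]phenyl]-3-phenylpropane-1,3-dione
Product: 20 7-hydroxy-5-methoxy-8-[(2R)-1-methylpiperidin-2-yl]-2-phenyl-4H-chromen-4-one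
Conditions: AcOH, H2SO4 (0.5 vol %), 60–80 °C
Reagents that add atoms: none
Why: Acid-catalysed cyclodehydration in which the phenol flanked by the acyl group and C2' adds to the benzoyl carbonyl (6-exo-trig) and loss of water forms O1–C2 and ring C, while the acyl-deactivated ring A and the moderate temperature are meant to suppress ionisation of the C2'–N bond so that the (R) centre from step 6 reaches the target.

Compound list
1 | 2,4,6-trihydroxybenzaldehyde | O=Cc1c(O)cc(O)cc1O | starting material
2 | 2,6-dihydroxy-4-methoxybenzaldehyde | COc1cc(O)c(C=O)c(O)c1 | intermediate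
3 | benzyl bromide | BrCc1ccccc1 | starting material
4 | 2,6-bis(benzyloxy)-4-methoxybenzaldehyde | COc1cc(OCc2ccccc2)c(C=O)c(OCc2ccccc2)c1 | intermediate
5 | 1,3-bis(benzyloxy)-2-ethenyl-5-methoxybenzene | COc1cc(OCc2ccccc2)c(C=C)c(OCc2ccccc2)c1 | intermediate
6 | dimethyl malonate | COC(=O)CC(=O)OC | starting material
7 | dimethyl 2-methylidenepropanedioate | COC(=O)C(=C)C(=O)OC | intermediate
8 | rac-dimethyl 2-[2,6-bis(benzyloxy)-4-methoxyphenyl]cyclobutane-1,1-dicarboxylate | COC(=O)C1(C(=O)OC)CCC1c1c(OCc2ccccc2)cc(OC)cc1OCc1ccccc1 | intermediate
9 | 1,3,5-trimethyl-1,3,5-triazinane | CN1CN(C)CN(C)C1 | starting material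
10 | N-methylmethanimine (not isolated) | CN=C | intermediate
11 | dimethyl (R)-6-[2,6-bis(benzyloxy)-4-methoxyphenyl]-1-methylpiperidine-3,3-dicarboxylate | COc1cc(OCc2ccccc2)c([C@H]2CCC(C(=O)OC)(C(=O)OC)CN2C)c(OCc2ccccc2)c1 | intermediate
12 | methyl (6R)-6-[2,6-bis(benzyloxy)-4-methoxyphenyl]-1-methylpiperidine-3-carboxylate (C3 epimers) | COc1cc(OCc2ccccc2)c([C@H]2CCC(C(=O)OC)CN2C)c(OCc2ccccc2)c1 | intermediate
13 | (6R)-6-[2,6-bis(benzyloxy)-4-methoxyphenyl]-1-methylpiperidine-3-carboxylic acid (C3 epimers) | COc1cc(OCc2ccccc2)c([C@H]2CCC(C(=O)O)CN2C)c(OCc2ccccc2)c1 | intermediate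
14 | 2-thioxopyridin-1(2H)-yl (6R)-6-[2,6-bis(benzyloxy)-4-methoxyphenyl]-1-methylpiperidine-3-carboxylate (Barton ester, not isolated) | COc1cc(OCc2ccccc2)c([C@H]2CCC(C(=O)On3ccccc3=S)CN2C)c(OCc2ccccc2)c1 | intermediate
15 | (R)-2-[2,6-bis(benzyloxy)-4-methoxyphenyl]-1-methylpiperidine | COc1cc(OCc2ccccc2)c([C@H]2CCCCN2C)c(OCc2ccccc2)c1 | intermediate
16 | 5-methoxy-2-[(2R)-1-methylpiperidin-2-yl]benzene-1,3-diol | COc1cc(O)c([C@H]2CCCCN2C)c(O)c1 | intermediate
17 | 1-[2,4-dihydroxy-6-methoxy-3-[(2R)-1-methylpiperidin-2-yl]phenyl]ethan-1-one | COc1cc(O)c([C@H]2CCCCN2C)c(O)c1C(C)=O | intermediate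
18 | benzoyl chloride | O=C(Cl)c1ccccc1 | starting material
19 | 1-[2,4-dihydroxy-6-methoxy-3-[(2R)-1-methylpiperidin-2-yl]phenyl]-3-phenylpropane-1,3-dione | COc1cc(O)c([C@H]2CCCCN2C)c(O)c1C(=O)CC(=O)c1ccccc1 | intermediate
20 | 7-hydroxy-5-methoxy-8-[(2R)-1-methylpiperidin-2-yl]-2-phenyl-4H-chromen-4-one | COc1cc(O)c([C@H]2CCCCN2C)c2oc(-c3ccccc3)cc(=O)c12 | target

Total step count: 13. Longest linear sequence: 12 steps (steps 1, 2, 3, 5 to 13; step 4 is a one-step side branch).

Steps most likely to fail

Step 6 (proposed new method). The capture of the benzylic cation may show too little facial discrimination, the amine nitrogens may bind copper and stop turnover, or the zwitterion may lose a proton to give the open-chain alkene. The fallback uses known auxiliary chemistry, sets out from 4 and comes back at 15, bypassing steps 5 to 9. Aldehyde 4 is condensed with (S)-2-methylpropane-2-sulfinamide (Ti(OEt)4, THF, 60 °C) to (S,E)-N-[[2,6-bis(benzyloxy)-4-methoxyphenyl]methylidene]-2-methylpropane-2-sulfinamide F1. Addition of Cl(CH2)4MgBr in CH2Cl2 at −48 °C through the cyclic transition state bound at the sulfinyl oxygen should give (S)-N-[(1R)-1-[2,6-bis(benzyloxy)-4-methoxyphenyl]-5-chloropentyl]-2-methylpropane-2-sulfinamide F2; if the ortho benzyloxy groups reverse the sense by chelation, the (R)-sulfinamide is taken instead. KOtBu in THF closes the ring by N-alkylation to (2R)-2-[2,6-bis(benzyloxy)-4-methoxyphenyl]-1-[(S)-tert-butylsulfinyl]piperidine F3. HCl in MeOH at 0 °C removes the auxiliary to give (R)-2-[2,6-bis(benzyloxy)-4-methoxyphenyl]piperidine F4, and reductive methylation (aqueous CH2O, NaBH(OAc)3, 1,2-dichloroethane) gives 15.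

Step 5. The Lewis acid may reopen the cyclobutane to the benzylic cation during the reaction or isolation, followed by proton loss to the open-chain alkene or by cationic oligomerisation of the styrene. The fallback abandons isolation of 8 and runs a sequential one-pot (2+2)/(4+2) process, setting out from 5 and 7 and coming back at 11. The chiral Cu(OTf)2–trisoxazoline complex of step 6 is used to promote the cycloaddition at −78 °C, and 9 is then dosed into the cold solution so that 8 is consumed as it forms. No compound outside the list is made (F0).

Step 11. Any uncomplexed amine may be N-acetylated, after which the C2'–N bond cleaves through the ortho-quinone-methide-like cation, or the bond may ionise reversibly under the Lewis acid and erode the configuration. The fallback is a Houben–Hoesch acylation, setting out from 16 and coming back at 17. With MeCN, dry HCl and ZnCl2 in Et2O at 0 °C the amine is protected as its ammonium salt and no acylating agent able to quaternise nitrogen is present; the product is 1-[2,4-dihydroxy-6-methoxy-3-[(2R)-1-methylpiperidin-2-yl]phenyl]ethan-1-imine F5, collected as its hydrochloride. Hydrolysis in water at 60 °C gives 17.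

Further compounds
F1 | step 6 | (S,E)-N-[[2,6-bis(benzyloxy)-4-methoxyphenyl]methylidene]-2-methylpropane-2-sulfinamide | CC(C)(C)[S@](=O)/N=C/c1c(OCc2ccccc2)cc(OC)cc1OCc1ccccc1
F2 | step 6 | (S)-N-[(1R)-1-[2,6-bis(benzyloxy)-4-methoxyphenyl]-5-chloropentyl]-2-methylpropane-2-sulfinamide | CC(C)(C)[S@](=O)N[C@H](CCCCCl)c1c(OCc2ccccc2)cc(OC)cc1OCc1ccccc1
F3 | step 6 | (2R)-2-[2,6-bis(benzyloxy)-4-methoxyphenyl]-1-[(S)-tert-butylsulfinyl]piperidine | CC(C)(C)[S@](=O)N1CCCC[C@@H]1c1c(OCc2ccccc2)cc(OC)cc1OCc1ccccc1
F4 | step 6 | (R)-2-[2,6-bis(benzyloxy)-4-methoxyphenyl]piperidine | COc1cc(OCc2ccccc2)c([C@H]2CCCCN2)c(OCc2ccccc2)c1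
F0 | step 5 | none | none
F5 | step 11 | 1-[2,4-dihydroxy-6-methoxy-3-[(2R)-1-methylpiperidin-2-yl]phenyl]ethan-1-imine | COc1cc(O)c([C@H]2CCCCN2C)c(O)c1C(C)=N
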